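**Retrosynthetic overview**

1. Labels used below (target 21): ring A = C1(CH3)=C2H–C3H2–C4H(Br)–C5(CH3)2–C6; ring B = C6–C7H2–C8H2–C9(CH3)(Cl)–C10H(Br)–C11H2; C6 is the spiro atom.
2. Last disconnection: ring B at C6–C7. Enabling feature: spiro C6 is bonded in ring A to C1, the carbon that bears the methyl group and the C1=C2 double bond, so C6 can be the nucleophilic end of a tetrasubstituted C6=C1 alkene whose C1 cation ends as C1=C2; C7 is a plain CH2 that can carry a triflate.
3. The C9–Cl/C10–Br pair (trans, both equatorial, Br cis to C5) is the opposite of what trans-diaxial addition to a ring B alkene should give. It is therefore set on the open chain by titanium-catalysed bromochlorination of a Z allylic alcohol (C8–OH), and C8 is then extended by C7.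
4. C10–C11 region: the chain is joined at C11 by allylation of a ring A allylic bromide with a Z alkenylmagnesium made from propargyl alcohol. Ring A (C4–Br, C5 gem-dimethyl) comes from prenol by bromochlorination, triflate alkylation of acetoacetate dianion (C2–C3) and bromochloride-solvolysis cyclisation (C5–C6).
5. Ring order: ring A in step 4, ring B in step 14.

Key step: step 14

Assumption: in each bromochlorination the enantiomer of the chiral Schiff-base ligand that delivers the stated configuration is used; both ligand enantiomers are equally accessible.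

**Route**

Step 1
Reactants: 1 3-methylbut-2-en-1-ol (prenol)
Product: 2 (2S)-2-bromo-3-chloro-3-methylbutan-1-ol
Conditions: NBS, ClTi(OiPr)3, chiral tridentate Schiff-base ligand (10 mol %), hexanes, −20 °C
Reagents that add atoms: N-bromosuccinimide, O=C1CCC(=O)N1Br; chlorotitanium triisopropoxide, CC(C)O[Ti](Cl)(OC(C)C)OC(C)C
Why: Titanium-catalysed enantioselective bromochlorination of an allylic alcohol: anti addition with chloride delivered to the tertiary carbon, and the ligand enantiomer sets the C–Br centre (future C4) as S.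

Step 2
Reactants: 2 (2S)-2-bromo-3-chloro-3-methylbutan-1-ol
Product: 3 (2S)-2-bromo-3-chloro-3-methylbutyl trifluoromethanesulfonate
Conditions: Tf2O, 2,6-lutidine, CH2Cl2, −78 °C
Reagents that add atoms: trifluoromethanesulfonic anhydride, O=S(=O)(OS(=O)(=O)C(F)(F)F)C(F)(F)F
Why: O-Sulfonylation of the primary alcohol at low temperature; no bond to the stereocentre is touched.

Step 3
Reactants: 3 (2S)-2-bromo-3-chloro-3-methylbutyl trifluoromethanesulfonate; 4 methyl acetoacetate (methyl 3-oxobutanoate)
Product: 6 methyl (6S)-6-bromo-7-chloro-7-methyl-3-oxooctanoate, via methyl acetoacetate dianion 5 (not isolated)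
Conditions: 4, NaH, THF, 0 °C; n-BuLi, 0 °C; then 3, −78 → −40 °C; 1 M HCl
Reagents that add atoms: none
Why: γ-Alkylation of the acetoacetate dianion (SN2 at the primary triflate), which at −78 °C should be much faster than attack at the secondary bromide or tertiary chloride.

Step 4
Reactants: 6 methyl (6S)-6-bromo-7-chloro-7-methyl-3-oxooctanoate
Product: 7 methyl (3S)-3-bromo-2,2-dimethyl-6-oxocyclohexane-1-carboxylate
Conditions: (CF3)2CHOH, 23 °C
Reagents that add atoms: none
Why: Bromochloride solvolysis and bromonium-initiated cation–olefin cyclisation: bromine-assisted ionisation of the tertiary chloride leaves the C–Br centre unchanged, and the β-keto ester enol closes ring A through carbon in a 6-endo chair (an O-cyclised enol ether should re-ionise in the acidic medium).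

Step 5
Reactants: 7 methyl (3S)-3-bromo-2,2-dimethyl-6-oxocyclohexane-1-carboxylate
Product: 8 methyl (5S)-5-bromo-6,6-dimethyl-2-(trifluoromethanesulfonyloxy)cyclohex-1-ene-1-carboxylate
Conditions: Tf2O, i-Pr2NEt, CH2Cl2, −78 °C
Reagents that add atoms: trifluoromethanesulfonic anhydride, O=S(=O)(OS(=O)(=O)C(F)(F)F)C(F)(F)F
Why: Enol triflate formation from the enolised β-keto ester; the amine base at −78 °C avoids a free enolate that could displace the C4 bromide.

Step 6
Reactants: 8 methyl (5S)-5-bromo-6,6-dimethyl-2-(trifluoromethanesulfonyloxy)cyclohex-1-ene-1-carboxylate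
Product: 9 methyl (5S)-5-bromo-2,6,6-trimethylcyclohex-1-ene-1-carboxylate
Conditions: CuI, MeLi (2 equiv), THF, 0 °C; then 8, −78 → −30 °C
Reagents that add atoms: lithium dimethylcuprate, [Li+].C[Cu-]C
Why: Cuprate addition–elimination on the β-triflyloxy enoate installs the C1 methyl group and the tetrasubstituted C6=C1 alkene; the neopentyl-type secondary bromide should be inert at this temperature.

Step 7
Reactants: 9 methyl (5S)-5-bromo-2,6,6-trimethylcyclohex-1-ene-1-carboxylate
Product: 10 [(5S)-5-bromo-2,6,6-trimethylcyclohex-1-en-1-yl]methanol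
Conditions: i-Bu2AlH, CH2Cl2, −78 → 0 °C; aq. potassium sodium tartrate
Reagents that add atoms: none
Why: 1,2-Reduction of the enoate to the allylic alcohol by an aluminium hydride that does not reduce alkyl bromides under these conditions.

Step 8
Reactants: 10 [(5S)-5-bromo-2,6,6-trimethylcyclohex-1-en-1-yl]methanol
Product: 11 (4S)-4-bromo-2-(bromomethyl)-1,3,3-trimethylcyclohex-1-ene
Conditions: CBr4, PPh3, CH2Cl2, 0 °C
Reagents that add atoms: carbon tetrabromide, BrC(Br)(Br)Br
Why: Appel bromination of the primary allylic alcohol under neutral conditions.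

Step 9
Reactants: 11 (4S)-4-bromo-2-(bromomethyl)-1,3,3-trimethylcyclohex-1-ene; 12 prop-2-yn-1-ol
Product: 14 (2Z)-4-[(5S)-5-bromo-2,6,6-trimethylcyclohex-1-en-1-yl]-2-methylbut-2-en-1-ol, via chelated alkenylmagnesium alkoxide 13 (not isolated)
Conditions: 12, MeMgBr (2.0 equiv), CuI (10 mol %), THF, −10 → 23 °C; then 11, −30 → 0 °C; dilute aq. HCl
Reagents that add atoms: methylmagnesium bromide, C[Mg]Br
Why: Copper-catalysed anti-carbomagnesiation of the propargylic alkoxide gives a five-membered chelate that holds magnesium cis to CH2O, and its copper-catalysed SN2 allylation at the primary carbon of 11 should therefore give the Z alkene with C8 and C11 cis.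

Step 10
Reactants: 14 (2Z)-4-[(5S)-5-bromo-2,6,6-trimethylcyclohex-1-en-1-yl]-2-methylbut-2-en-1-ol
Product: 15 (2R,3R)-3-bromo-4-[(5S)-5-bromo-2,6,6-trimethylcyclohex-1-en-1-yl]-2-chloro-2-methylbutan-1-ol
Conditions: NBS, ClTi(OiPr)3, chiral tridentate Schiff-base ligand (20 mol %), hexanes–CH2Cl2, −20 °C
Reagents that add atoms: N-bromosuccinimide, O=C1CCC(=O)N1Br; chlorotitanium triisopropoxide, CC(C)O[Ti](Cl)(OC(C)C)OC(C)C
Why: Hydroxyl-directed titanium-catalysed enantioselective bromochlorination: anti addition across the Z alkene puts Cl on tertiary C9 and Br on C10 in the trans relationship of the target, the ligand sets 9R,10R, and reaction inside the titanium alkoxide should leave the unbound tetrasubstituted ring alkene alone.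

Step 11
Reactants: 15 (2R,3R)-3-bromo-4-[(5S)-5-bromo-2,6,6-trimethylcyclohex-1-en-1-yl]-2-chloro-2-methylbutan-1-ol
Product: 16 (2R,3R)-3-bromo-4-[(5S)-5-bromo-2,6,6-trimethylcyclohex-1-en-1-yl]-2-chloro-2-methylbutanal
Conditions: Dess–Martin periodinane, CH2Cl2, 0 → 23 °C
Reagents that add atoms: none
Why: Dess–Martin oxidation of the primary alcohol; the aldehyde has no α-hydrogen, so C9 can neither epimerise nor eliminate.

Step 12
Reactants: 16 (2R,3R)-3-bromo-4-[(5S)-5-bromo-2,6,6-trimethylcyclohex-1-en-1-yl]-2-chloro-2-methylbutanal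
Product: 17 (4S)-4-bromo-2-[(2R,3R)-2-bromo-3-chloro-3-methylpent-4-en-1-yl]-1,3,3-trimethylcyclohex-1-ene
Conditions: Ph3PCH3Br, KN(SiMe3)2, THF, 0 °C; then 16, −78 → 0 °C
Reagents that add atoms: methylenetriphenylphosphorane, C=P(c1ccccc1)(c1ccccc1)c1ccccc1
Why: Wittig methylenation of a non-enolisable aldehyde adds C7; carbonyl addition at −78 °C should outrun dehydrohalogenation by the ylide, and the allylic chloride is carried on without storage.

Step 13
Reactants: 17 (4S)-4-bromo-2-[(2R,3R)-2-bromo-3-chloro-3-methylpent-4-en-1-yl]-1,3,3-trimethylcyclohex-1-ene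
Product: 19 (3R,4R)-4-bromo-5-[(5S)-5-bromo-2,6,6-trimethylcyclohex-1-en-1-yl]-3-chloro-3-methylpentan-1-ol, via B-alkyl-9-BBN adduct 18 (not isolated)
Conditions: 9-BBN, THF, 0 → 23 °C; then H2O2, pH 7 phosphate buffer, 0 → 23 °C
Reagents that add atoms: hydrogen peroxide, OO
Why: Anti-Markovnikov hydroboration–oxidation of the monosubstituted alkene (9-BBN does not add to the tetrasubstituted ring alkene), with buffered oxidation to avoid 1,3-elimination of the γ-chloroalkylborane.

Step 14
Reactants: 19 (3R,4R)-4-bromo-5-[(5S)-5-bromo-2,6,6-trimethylcyclohex-1-en-1-yl]-3-chloro-3-methylpentan-1-ol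
Product: 21 (4S,6R,9R,10R)-4,10-dibromo-9-chloro-1,5,5,9-tetramethylspiro[5.5]undec-1-ene, via primary triflate 20 (not isolated)
Conditions: Tf2O, 2,6-di-tert-butyl-4-methylpyridine, CH2Cl2, −78 °C; then MeNO2, −20 → 23 °C
Reagents that add atoms: none
Why: Proposed new method: the tetrasubstituted C6=C1 alkene of ring A displaces the primary C7 triflate through its π bond (alkene participation, SN2 at C7), the tertiary C1 cation so formed loses the C2 proton, and the C1=C2 alkene of the target results; the closest known reaction types are the solvolytic π-cyclisation of primary alkenyl arenesulfonates and the biomimetic cation–olefin spirocyclisation that leads to chamigrenes, here moved to a primary triflate in a non-ionising medium so that the tertiary C9 chloride is not ionised. Ring B closes by 6-exo attack of C6 on C7 through a chair (attack by C1 would need a seven-membered ring). The new stereocentre C6 is set by two elements that point the same way: C7 adds to the alkene face anti to the pseudoaxial C5 methyl group, that is trans to the equatorial C4 bromide, and the tether folds as a chair with Cl (C9) and Br (C10) equatorial and the quaternary C5 equatorial on the new ring, which is the all-equatorial arrangement of the target. The step needs C6 rather than C1 attack, endocyclic (Zaitsev) proton loss and an intact C9–Cl bond; the six-membered chair, elimination within the tight ion pair and the absence of an ionising solvent are meant to secure them.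

**Compound list**

1 | 3-methylbut-2-en-1-ol (prenol) | CC(C)=CCO | starting material
2 | (2S)-2-bromo-3-chloro-3-methylbutan-1-ol | OC[C@H](Br)C(C)(C)Cl | intermediate
3 | (2S)-2-bromo-3-chloro-3-methylbutyl trifluoromethanesulfonate | FC(F)(F)S(=O)(=O)OC[C@H](Br)C(C)(C)Cl | intermediate
4 | methyl acetoacetate (methyl 3-oxobutanoate) | COC(=O)CC(C)=O | starting material
5 | methyl acetoacetate dianion (sodium lithium dienediolate) | [Na+].[Li+].COC([O-])=CC([O-])=C | intermediate
6 | methyl (6S)-6-bromo-7-chloro-7-methyl-3-oxooctanoate | COC(=O)CC(=O)CC[C@H](Br)C(C)(C)Cl | intermediate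
7 | methyl (3S)-3-bromo-2,2-dimethyl-6-oxocyclohexane-1-carboxylate (C1 epimers, partly enolised) | COC(=O)C1C(=O)CC[C@H](Br)C1(C)C | intermediate
8 | methyl (5S)-5-bromo-6,6-dimethyl-2-(trifluoromethanesulfonyloxy)cyclohex-1-ene-1-carboxylate | COC(=O)C1=C(OS(=O)(=O)C(F)(F)F)CC[C@H](Br)C1(C)C | intermediate
9 | methyl (5S)-5-bromo-2,6,6-trimethylcyclohex-1-ene-1-carboxylate | COC(=O)C1=C(C)CC[C@H](Br)C1(C)C | intermediate
10 | [(5S)-5-bromo-2,6,6-trimethylcyclohex-1-en-1-yl]methanol | OCC1=C(C)CC[C@H](Br)C1(C)C | intermediate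
11 | (4S)-4-bromo-2-(bromomethyl)-1,3,3-trimethylcyclohex-1-ene | BrCC1=C(C)CC[C@H](Br)C1(C)C | intermediate
12 | prop-2-yn-1-ol (propargyl alcohol) | C#CCO | starting material
13 | 4-methyl-2,5-dihydro-1,2-oxamagnesole (chelated Z alkenylmagnesium alkoxide) | CC1=C[Mg]OC1 | intermediate
14 | (2Z)-4-[(5S)-5-bromo-2,6,6-trimethylcyclohex-1-en-1-yl]-2-methylbut-2-en-1-ol | OC/C(C)=C\CC1=C(C)CC[C@H](Br)C1(C)C | intermediate
15 | (2R,3R)-3-bromo-4-[(5S)-5-bromo-2,6,6-trimethylcyclohex-1-en-1-yl]-2-chloro-2-methylbutan-1-ol | OC[C@@](C)(Cl)[C@H](Br)CC1=C(C)CC[C@H](Br)C1(C)C | intermediate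
16 | (2R,3R)-3-bromo-4-[(5S)-5-bromo-2,6,6-trimethylcyclohex-1-en-1-yl]-2-chloro-2-methylbutanal | O=C[C@@](C)(Cl)[C@H](Br)CC1=C(C)CC[C@H](Br)C1(C)C | intermediate
17 | (4S)-4-bromo-2-[(2R,3R)-2-bromo-3-chloro-3-methylpent-4-en-1-yl]-1,3,3-trimethylcyclohex-1-ene | C=C[C@@](C)(Cl)[C@H](Br)CC1=C(C)CC[C@H](Br)C1(C)C | intermediate
18 | 9-{(3R,4R)-4-bromo-5-[(5S)-5-bromo-2,6,6-trimethylcyclohex-1-en-1-yl]-3-chloro-3-methylpentyl}-9-borabicyclo[3.3.1]nonane | C1CC2CCCC(C1)B2CC[C@@](C)(Cl)[C@H](Br)CC1=C(C)CC[C@H](Br)C1(C)C | intermediate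
19 | (3R,4R)-4-bromo-5-[(5S)-5-bromo-2,6,6-trimethylcyclohex-1-en-1-yl]-3-chloro-3-methylpentan-1-ol | OCC[C@@](C)(Cl)[C@H](Br)CC1=C(C)CC[C@H](Br)C1(C)C | intermediate
20 | (3R,4R)-4-bromo-5-[(5S)-5-bromo-2,6,6-trimethylcyclohex-1-en-1-yl]-3-chloro-3-methylpentyl trifluoromethanesulfonate | FC(F)(F)S(=O)(=O)OCC[C@@](C)(Cl)[C@H](Br)CC1=C(C)CC[C@H](Br)C1(C)C | intermediate
21 | (4S,6R,9R,10R)-4,10-dibromo-9-chloro-1,5,5,9-tetramethylspiro[5.5]undec-1-ene (locants as labelled in the overview; 2,10-dibromo-3-chloro-α-chamigrene) | CC1=CC[C@H](Br)C(C)(C)[C@@]12CC[C@@](C)(Cl)[C@H](Br)C2 | target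

**Step count and risks**

Total step count: 14. Longest linear sequence: 14 steps (1 to 21); 4 and 12 are bought and enter in steps 3 and 9.

Steps most likely to fail:

1. Step 14 (proposed new method). The hindered π bond may displace the triflate too slowly, so that 1,4-bromine participation, elimination, or proton loss toward the C1 methyl group (exocyclic alkene) takes over. The fallback uses known chemistry, sets out from 19 and returns at 21. Dess–Martin oxidation of 19 should give the aldehyde (3R,4R)-4-bromo-5-[(5S)-5-bromo-2,6,6-trimethylcyclohex-1-en-1-yl]-3-chloro-3-methylpentanal F1, which is used at once at −78 °C because a β-chloro aldehyde can lose HCl. Me2AlCl in CH2Cl2 should then close ring B by a type 1 intramolecular carbonyl–ene (Prins) reaction: C6 adds to C7 on the same face as in step 14 and the C2 hydrogen passes to oxygen, which gives the C1=C2 alkene and the 7-hydroxy derivative of 21 (C7 epimers) F2. Its S-methyl xanthate F3 (KN(SiMe3)2, CS2, MeI, −78 °C) is then reduced by the tin-free Barton–McCombie protocol (dilauroyl peroxide, 2-propanol, reflux), whose carbon-centred chain carriers should spare the alkyl bromides, to give 21.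

2. Step 10. Chemoselectivity may be lost if electrophilic bromine is taken up by the electron-rich tetrasubstituted ring alkene, or if that alkene intercepts the bromonium ion. The fallback sets out from 14 and returns at 15. Sharpless asymmetric epoxidation (Ti(OiPr)4, the diethyl tartrate enantiomer that gives the epoxide shown, t-BuOOH, CH2Cl2, −20 °C) is confined to the allylic alkene and should give {(2R,3S)-3-{[(5S)-5-bromo-2,6,6-trimethylcyclohex-1-en-1-yl]methyl}-2-methyloxiran-2-yl}methanol F4. Opening at C10 with bromide under Ti(OiPr)4 mediation (Et2NH2Br) inverts C10 and should give (2R,3R)-3-bromo-4-[(5S)-5-bromo-2,6,6-trimethylcyclohex-1-en-1-yl]-2-methylbutane-1,2-diol F5. HCl in CH2Cl2–dioxane at 0 °C then replaces the tertiary hydroxyl by chloride with retention through the bromonium ion (anchimeric assistance), which gives 15.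

3. Step 3. The strongly basic dianion may dehydrobrominate the β-bromo triflate instead of substituting it. The fallback sets out from 3 and returns at 6. Copper-catalysed coupling of 3 with allylmagnesium bromide (CuI, THF, −78 °C) should give (5S)-5-bromo-6-chloro-6-methylhept-1-ene F6. Ozonolysis (O3, CH2Cl2, −78 °C; Me2S) gives (4S)-4-bromo-5-chloro-5-methylhexanal F7. The Roskamp reaction with methyl diazoacetate and catalytic SnCl2 in CH2Cl2 then gives the β-keto ester 6.

**Further compounds**

F1 | step 14 | (3R,4R)-4-bromo-5-[(5S)-5-bromo-2,6,6-trimethylcyclohex-1-en-1-yl]-3-chloro-3-methylpentanal | O=CC[C@@](C)(Cl)[C@H](Br)CC1=C(C)CC[C@H](Br)C1(C)C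
F2 | step 14 | 7-hydroxy derivative of 21 (hydroxyl on C7, both epimers; other centres as in 21) | CC1=CC[C@H](Br)C(C)(C)[C@@]12C(O)C[C@@](C)(Cl)[C@H](Br)C2
F3 | step 14 | S-methyl xanthate of F2 (O-alkyl S-methyl carbonodithioate at C7) | CC1=CC[C@H](Br)C(C)(C)[C@@]12C(OC(=S)SC)C[C@@](C)(Cl)[C@H](Br)C2
F4 | step 10 | {(2R,3S)-3-{[(5S)-5-bromo-2,6,6-trimethylcyclohex-1-en-1-yl]methyl}-2-methyloxiran-2-yl}methanol | OC[C@@]1(C)O[C@H]1CC2=C(C)CC[C@H](Br)C2(C)C
F5 | step 10 | (2R,3R)-3-bromo-4-[(5S)-5-bromo-2,6,6-trimethylcyclohex-1-en-1-yl]-2-methylbutane-1,2-diol | OC[C@@](C)(O)[C@H](Br)CC1=C(C)CC[C@H](Br)C1(C)C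
F6 | step 3 | (5S)-5-bromo-6-chloro-6-methylhept-1-ene | C=CCC[C@H](Br)C(C)(C)Cl
F7 | step 3 | (4S)-4-bromo-5-chloro-5-methylhexanal | O=CCC[C@H](Br)C(C)(C)Cl
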